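## Retrosynthetic overview

1. Chain locants used below: C1H3–C2(Me)(Cl)–C3HBr–C4H2–C5HBr–C6(Me)(Cl)–C7H(O)–C8H2; the target is 3R,5S,6R,7R.
2. C5–C8 half: enynol 1 → dienol 2 → Sharpless epoxy alcohol 3 (sets C6 and C7) → chlorodiol 4 (chloride opens the 6,7-oxirane at C6 with inversion) → tosylate 5 → vinyl chloro-oxirane 6.
3. C1–C3 half: vinyl bromide 7 → gem-dibromide 8 by ionic Br–Cl addition.
4. Key disconnection C3–C4, made together with the C5–Br bond: 6 + 8 → 9 in the last step by intermolecular bromine-atom-transfer radical addition, which also creates C3 and C5. No protecting groups.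
5. Rings: only oxiranes. The 6,7-oxirane is formed in step 2 and opened in step 3; the final 7,8-oxirane is closed in step 4, before the radical coupling.

## Route

Step 1
Reactants: 1 (2E)-3-methylpent-2-en-4-yn-1-ol
Product: 2 (2E)-3-methylpenta-2,4-dien-1-ol
Conditions: H2 (1 atm, stopped at 1.0 equiv uptake), Pd/CaCO3 poisoned with Pb(OAc)2 (5 wt %), quinoline, EtOAc, 0–20 °C
Reagents that add atoms: none
Why: Lindlar-type semihydrogenation over Pd/CaCO3–Pb(OAc)2 stops a terminal alkyne at the vinyl stage and leaves the E-trisubstituted alkene and the alcohol alone; no stereocentre is formed.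

Step 2
Reactants: 2 (2E)-3-methylpenta-2,4-dien-1-ol
Product: 3 [(2R,3R)-3-ethenyl-3-methyloxiran-2-yl]methanol
Conditions: Ti(OiPr)4 (10 mol %), D-(−)-diethyl tartrate (12 mol %), t-BuOOH (2 equiv, anhydrous in isooctane), 4 Å MS, CH2Cl2, −25 °C; citric acid work-up
Reagents that add atoms: tert-butyl hydroperoxide, CC(C)(C)OO
Why: Katsuki–Sharpless asymmetric epoxidation: the Ti(OiPr)4/tartrate catalyst binds the allylic alcohol so only the 2,3-alkene reacts, and D-(−)-tartrate gives the 2R,3R oxirane (the sense that turns geraniol into 2R,3R-epoxygeraniol), which fixes C7 and, after the inversion in step 3, C6.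

Step 3
Reactants: 3 [(2R,3R)-3-ethenyl-3-methyloxiran-2-yl]methanol
Product: 4 (2R,3S)-3-chloro-3-methylpent-4-ene-1,2-diol
Conditions: ClTi(OiPr)3 (1.5 equiv), CH2Cl2, −20 → 0 °C; aqueous tartaric acid work-up; used promptly
Reagents that add atoms: chlorotitanium triisopropoxide, CC(C)O[Ti](Cl)(OC(C)C)OC(C)C
Why: Titanium-assisted regioselective opening of a 2,3-epoxy alcohol at C3 (Sharpless–Caron type), reinforced here because that carbon is tertiary and allylic: chloride is delivered from the chelated titanium to C6 with inversion (3R → 3S) while the C7–O bond is untouched.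

Step 4
Reactants: 4 (2R,3S)-3-chloro-3-methylpent-4-ene-1,2-diol
Product: 6 (2R)-2-[(2S)-2-chlorobut-3-en-2-yl]oxirane, via primary monotosylate 5 (not isolated)
Conditions: TsCl (1.05 equiv), Bu2SnO (2 mol %), Et3N (1.2 equiv), CH2Cl2, 0 °C; then DBU (1.5 equiv), 0 → 20 °C; product kept as a concentrated solution (volatile)
Reagents that add atoms: none
Why: Bu2SnO-catalysed sulfonylation picks the primary hydroxyl, and the secondary alkoxide then closes the oxirane by intramolecular Williamson displacement of the primary tosylate (far faster than attack on the tertiary chloride), so C7 keeps its configuration because its C–O bond is never broken.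

Step 5
Reactants: 7 1-bromo-2-methylprop-1-ene
Product: 8 1,1-dibromo-2-chloro-2-methylpropane
Conditions: NBS (1.1 equiv), HCl (4 M in dioxane, 1.2 equiv), CH2Cl2, −20 → 0 °C, dark
Reagents that add atoms: N-bromosuccinimide, O=C1CCC(=O)N1Br; hydrogen chloride, Cl
Why: Ionic Markovnikov bromochlorination: BrCl formed from NBS and HCl puts electrophilic bromine on the bromine-bearing carbon and chloride on the tertiary cationic carbon, giving the tertiary chloride next to a CHBr2 group; no stereocentre.

Step 6
Reactants: 6 (2R)-2-[(2S)-2-chlorobut-3-en-2-yl]oxirane; 8 1,1-dibromo-2-chloro-2-methylpropane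
Product: 9 (2R)-2-[(2R,3S,5R)-3,5-dibromo-2,6-dichloro-6-methylheptan-2-yl]oxirane
Conditions: 8 (5 equiv, excess recovered), Mn2(CO)10 (10 mol %), PhCF3, degassed, blue LEDs, 20 °C; preparative HPLC on silica
Reagents that add atoms: none
Why: Proposed new method: a Kharasch-type bromine-atom-transfer radical chain addition of an unactivated secondary gem-dibromide, in which photogenerated Mn(CO)5 radicals abstract Br from 8, the resulting α-bromo-β-chloro radical adds to the unhindered CH2 terminus of 6 (which has no allylic hydrogen to stop the chain) to form C3–C4, and the C5 radical takes Br from a further molecule of 8 (its C–Br bond is weakened by the second bromine, and the excess at 20 °C lets transfer outrun telomerisation and β-chlorine loss); the closest known chemistry is the Kharasch addition of bromoform and Mn2(CO)10-photoinitiated atom-transfer additions of polyhalides; C5 is set because the β C–Cl bond aligns with the half-filled orbital and Br enters anti to Cl in the rotamer that puts methyl, not oxiranyl, beside the C4 methylene, giving 5S (estimated 3–4:1, the formal anti Br/Cl adduct of an E-alkene), whereas C3 forms in the C–C bond step with no nearby stereocentre, so 9 and its C3 epimer are expected near 1:1 and are separated (the S → R change at C6 is only a priority change).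

## Compound list

1 | (2E)-3-methylpent-2-en-4-yn-1-ol | C#C/C(C)=C/CO | starting material
2 | (2E)-3-methylpenta-2,4-dien-1-ol | C=C/C(C)=C/CO | intermediate
3 | [(2R,3R)-3-ethenyl-3-methyloxiran-2-yl]methanol | OC[C@H]1O[C@]1(C)C=C | intermediate
4 | (2R,3S)-3-chloro-3-methylpent-4-ene-1,2-diol | C=C[C@](C)(Cl)[C@H](O)CO | intermediate
5 | (2R,3S)-3-chloro-2-hydroxy-3-methylpent-4-en-1-yl 4-methylbenzenesulfonate | C=C[C@](C)(Cl)[C@H](O)COS(=O)(=O)c1ccc(C)cc1 | intermediate
6 | (2R)-2-[(2S)-2-chlorobut-3-en-2-yl]oxirane | C=C[C@](C)(Cl)[C@H]1CO1 | intermediate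
7 | 1-bromo-2-methylprop-1-ene | CC(C)=CBr | starting material
8 | 1,1-dibromo-2-chloro-2-methylpropane | CC(C)(Cl)C(Br)Br | intermediate
9 | (2R)-2-[(2R,3S,5R)-3,5-dibromo-2,6-dichloro-6-methylheptan-2-yl]oxirane | CC(C)(Cl)[C@H](Br)C[C@H](Br)[C@](C)(Cl)[C@H]1CO1 | target

## Step count and risks

Total step count: 6. Longest linear sequence: 5 steps (steps 1, 2, 3, 4 and 6).

Most likely to fail, first: step 6. Compound 8 is only a moderate bromine donor, the oxirane of 6 may be opened by traces of HBr, and C3 is formed without control, so at best about half of the adduct is 9. The fallback sets out from 4 (with 8) and returns at 9, moving the ring closure behind the radical coupling. The same Mn2(CO)10/blue-light addition of 8 is run on the chlorodiol 4, whose free hydroxyls are inert to the chain and whose bulkier CH(OH)CH2OH group should sharpen the anti-to-chlorine delivery at C5. The diol diastereomers are separated on silica to give (2R,3R,4S,6R)-4,6-dibromo-3,7-dichloro-3,7-dimethyloctane-1,2-diol F1. TsCl/Bu2SnO/Et3N then gives (2R,3R,4S,6R)-4,6-dibromo-3,7-dichloro-2-hydroxy-3,7-dimethyloctyl 4-methylbenzenesulfonate F2, which DBU at 0 °C closes to 9.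

Second: step 3. The vinyl oxirane can ionise to an allyl cation (loss of configuration at C6) or take chloride at the vinyl terminus with allylic transposition. The fallback sets out from 1 and returns at 4, carrying the alkyne as a masked vinyl group. Sharpless epoxidation of 1 itself with D-(−)-diethyl tartrate gives [(2R,3R)-3-ethynyl-3-methyloxiran-2-yl]methanol F3. ClTi(OiPr)3 opens it at the tertiary propargylic carbon, where no transposition is possible and ionisation is harder, to give (2R,3S)-3-chloro-3-methylpent-4-yne-1,2-diol F4. Semihydrogenation of F4 over Pd/CaCO3–Pb(OAc)2 with quinoline then gives 4.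

Third: step 2. The epoxy alcohol 3 is small, water-soluble and prone to opening by isopropoxide or tartrate at its tertiary allylic carbon, so isolation may be poor. The fallback sets out from 2 and returns at 5, never isolating 3 or 4. After the epoxidation, TsCl and Et3N are added to the cold reaction mixture and the product is isolated as [(2R,3R)-3-ethenyl-3-methyloxiran-2-yl]methyl 4-methylbenzenesulfonate F5. Anhydrous HCl in Et2O at −78 °C opens F5 at the tertiary allylic carbon through a tight ion pair with inversion, which gives 5 directly; DBU then closes 5 to 6 as in step 4.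

Further compounds
F1 | step 6 | (2R,3R,4S,6R)-4,6-dibromo-3,7-dichloro-3,7-dimethyloctane-1,2-diol | CC(C)(Cl)[C@H](Br)C[C@H](Br)[C@](C)(Cl)[C@H](O)CO
F2 | step 6 | (2R,3R,4S,6R)-4,6-dibromo-3,7-dichloro-2-hydroxy-3,7-dimethyloctyl 4-methylbenzenesulfonate | CC(C)(Cl)[C@H](Br)C[C@H](Br)[C@](C)(Cl)[C@H](O)COS(=O)(=O)c1ccc(C)cc1
F3 | step 3 | [(2R,3R)-3-ethynyl-3-methyloxiran-2-yl]methanol | OC[C@H]1O[C@]1(C)C#C
F4 | step 3 | (2R,3S)-3-chloro-3-methylpent-4-yne-1,2-diol | C#C[C@](C)(Cl)[C@H](O)CO
F5 | step 2 | [(2R,3R)-3-ethenyl-3-methyloxiran-2-yl]methyl 4-methylbenzenesulfonate | Cc1ccc(cc1)S(=O)(=O)OC[C@H]1O[C@]1(C)C=C
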